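With steps this slow I count turnovers rather than minutes: a step's rate constant, times its partner's concentration, times the run.

| setting | theta | eta | delta | zeta |
|---|---|---|---|---|
| starting material | 0.10 M | 0.10 M | 0.10 M | 0.10 M (fed, over 8.00 d) |
| reagent | 0.200 M (fed, over 8.00 d) | 0.200 M | 0.200 M | 0.200 M |
| second substrate | 0.100 M | 0.100 M | 0.100 M | 0.100 M |
| time | 8.0 d | 8.0 d |  | 8.0 d |
| remark | all but reagent at the start; reagent goes in evenly over 8.00 d, the run ends at 8.0 d | a closed flask charged with all of it at once and left for 8.0 d | a single well-mixed tank run continuously and read at steady state, 8.0 d in it on average | all but starting material at the start; starting material goes in evenly over 8.00 d, the run ends at 8.0 d |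

    starting material ⇌ dormant form (K1 = 1.2, k1 = 4.27 × 10⁻⁴ min⁻¹)
    starting material + second substrate → cross product (k2 = 1.65 × 10⁻⁴ M⁻¹ min⁻¹)
    second substrate + reagent → second product (k3 = 3.14 × 10⁻⁴ M⁻¹ min⁻¹)
    starting material + reagent ⇌ target (K4 = 19 M⁻¹, k4 = 0.00340 M⁻¹ min⁻¹)

- the set-up with the highest amount of target at the outlet or at the end, in percent of the starting material put in ("none" if the first two lie within 2 percentage points) (theta / eta / delta / zeta / none)
- amount of target at the outlet or at the end, in percent of the starting material put in, theta
- amount of target at the outlet or at the end, in percent of the starting material put in, eta
- amount of target at the outlet or at the end, in percent of the starting material put in, delta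
- amount of target at the outlet or at the end, in percent of the starting material put in, zeta

- the stated concentrations are those of everything mixed, before any reaction; amounts are the same in each set-up
- the feed brings no volume worth counting
- run time (theta): 8.0 d

I reckon eta, the closed flask. I guess that about half of the starting material ends up bound, which takes a quarter of the reagent charge and leaves a reagent fraction of 0.750. Over 8.0 d, the ladder of counts reads, from the top rung down:

binding of starting material to reagent: 5.88
passage of starting material to the dormant form: 4.92
reagent with second substrate: 0.543
free starting material with second substrate: 0.190

The third count is the one I carry: the waste count, the turnovers of second substrate on the reagent left after binding.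

The top two rungs turn over many times more than the third, so I treat them as a pre-equilibrium by the end of eta. The third is below one turnover, so it goes on draining reagent through the whole run. The fourth is lower still, and I drop it. This gives:

second substrate left: exp(−waste count) = 0.581
reagent fraction it takes: 0.209
reagent fraction free: 0.541
target per free starting material: 2.05, against 1.2 dormant form
target: 48.3%

That lands near the half I guessed. Theta and zeta feed one partner evenly, and I expect them to lag eta, but I reckon neither them nor delta.

The forecast says 41% for theta, 49.5% for eta, 43.5% for delta and 42.5% for zeta, with eta best, noting that “relaxation takes about 3 d, so the flask reaches quasi-equilibrium”. The simulation gives 40.8%, 48.8%, 43.6% and 43.2% in that order, with eta best.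

Eta holds 58.9% of its second substrate at 8.00 d, where the waste count left 58.1%. At 8.00 d in zeta, forward binding alone uses reagent 5.5 times as fast as the path to second product does, while it uses starting material at 0.91 of the forward rate of the path to the dormant form. In the zeta flask with 0.80 M of reagent, I take the reagent less the starting-material charge, which gives a waste count of 2.53 and leaves 7.95% of the second substrate; that flask holds 8.0%.

All constants were drawn at random within sensible limits; the run is a simulation.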